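The ratio of two logarithms was what I carried through this flask: s = ln f_L / ln f_R, with f_L and f_R the parts of the left-handed and right-handed substrate left of their own charges. I assumed both substrates see the same partner and catalyst, so that s holds however these run down. The symmetric case, s = 1, is the zero of the scale: there eS, the excess of right-handed substrate, stays zero.

| flask | left-handed substrate | right-handed substrate | partner | catalyst | added ligand | remark | time |
|---|---|---|---|---|---|---|---|
| spring | 0.10 M | 0.10 M | 0.15 M | 5 mM | 20 mM | run made earlier |  |
| dusk | 0.10 M | 0.10 M | 0.60 M | 5 mM | 20 mM | run made earlier |  |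
| flask | 0.10 M | 0.10 M | 0.300 M | 5.0 mM | 20 mM |  | 15 min |

| run | time / min | left-handed substrate / % | right-handed substrate / % | left-handed product / % |
|---|---|---|---|---|
| spring | 1.00 | 49.4 | 50.2 | 1.7 |
| spring | 3.00 | 42.7 | 45.5 | 4.4 |
| spring | 6.00 | 42.1 | 44.5 | 6.4 |
| spring | 10.0 | 37.4 | 41.2 | 9.5 |
| dusk | 1.00 | 43.1 | 45.5 | 5.6 |
| dusk | 3.00 | 34.6 | 38.3 | 15.9 |
| dusk | 6.00 | 22.2 | 32.6 | 24.4 |
| dusk | 10.0 | 12.6 | 25.4 | 30.4 |

(standard deviation of a reading: 1 percentage point)

* part of the left-handed substrate and right-handed substrate charged together that has reacted at 15 min
* excess of left-handed product over right-handed product in the product at 15 min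
* excess of right-handed substrate over left-handed substrate among what is left of the two at 15 min

- catalyst is single-handed; left-handed substrate and right-handed substrate are mirror images of each other, charged as a racemate, each of them at the stated concentration
- an excess is the difference of the two amounts in percent of their sum
- an excess is below zero if the other one leads

At the last reading spring gave 1.50 and dusk 2.04. I took these as lower and upper bound and kept their mean, 1.77, as the selectivity factor, the ratio of those logarithms.

For f_R I took ln f_R as proportional to mean partner times time, scaled on dusk, where less substrate was left than in spring. I assumed one partner per substrate and, for this flask, a guessed c, the part of the two substrates charged that has reacted, of 0.5: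

mean partner, dusk: 0.538 M; this flask: 0.250 M

f_R = 62.4%; f_L = f_R^s = 43.4%

c = 47.1%; eS = 17.9%

Spring's s put eS at 11.7% and dusk's at 24.0%. At dusk, left-handed product (30.4%) stood below the left-handed substrate lost (37.4%), so I placed eP, the excess of left-handed over right-handed product, between zero and the excess of the substrate losses, 20.1%.

The forecast gave 50%, −1% and 18%, with eS inside my bracket and eP just below it, calling eP “the least certain number”.

The flask gave c = 48.2%, eP = 4.60% and eS = 17.4%.

    partner + catalyst + left-handed substrate → catalyst + left-handed product (k = 1.45 /M²/s)
    partner + catalyst + right-handed substrate → catalyst + right-handed product (k = 0.848 /M²/s)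
    left-handed product ⇌ right-handed product (k = 0.00136 /s)
    partner → decomposed reagent (k = 3.73 × 10⁻⁵ /s)
    catalyst + added ligand ⇌ idle complex, settled at all times (K = 47.0 /M)

This flask kept 43% of its left-handed and 61% of its right-handed substrate at 15.0 min, which gives s = 1.71. The neighbour charged with 1.2 M of partner reached c = 93.1% and kept 5.67% of right-handed substrate, so f_R = 11.3% there. My s then gave that neighbour f_L = 2.13% and eS = 68.3%. The neighbour itself held 2.4% of its left-handed substrate and stood at eS = 64.9%.

(The earlier runs and the new flask were generated by integration for an exercise, noise included.)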